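**Retrosynthetic overview**

1. Numbering: ring A is the cyclohexane (C1 carbinol, C2 methylidene carbon, C3–C5 CH2, C6 CMe2); ring B is the 1,2-dioxane (O1, O2, C3 = CH, C4, C5, C6 = quaternary carbon).
2. Ring A is closed first, at C4–C5, by ring-closing metathesis of an acyclic triene (C2 as ketone, C4 and C5 as CH=CH2 termini). In the same flask the isopropenyl end (future C6 and methyl of ring B) is cross-metathesised with a homoallylic alcohol from (R)-Roche ester, which brings C3–C5 of ring B and the propanoate carbons with both their stereocentres.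
3. Enabling feature: C4 and C5 of ring A are unsubstituted CH2 groups, and C1 and C6 are vicinal fully substituted carbons that press the vinyl group on C6 and the allyl ketone at C2 together; C6 of ring B carries a methyl group and can therefore travel as an isopropenyl group that does not cyclise.
4. C1 (S) is set by a copper bis(oxazoline) Mukaiyama aldol of an α-keto ester (C1, C2) with a thioisobutyrate silyl ketene acetal (C6, its methyls, C5).
5. Ring B is closed second: cobalt-catalysed hydroperoxysilylation at C6, then displacement of a C3 mesylate by the peroxide anion with inversion. C6 of ring B is the one centre not controlled (epimers separated after ring closure). The C2 methylidene stays masked as a β-hydroxysilane until the last step.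

Key step: step 12

Assumption: step 4 follows the facial sense established for this catalyst class with pyruvate esters ((S,S)-ligand, si face); centres written without configuration (C2 of ring A in 24–31 and F1–F3, the thioester α-carbon of F5, C4 of F7) are epimer mixtures whose configuration is destroyed later.

**Route**

Step 1
Reactants: 1 2-methylpropanoyl chloride; 2 ethanethiol
Product: 3 S-ethyl 2-methylpropanethioate
Conditions: pyridine, CH2Cl2, 0 °C to rt
Reagents that add atoms: none
Why: Acylation of the thiol by the acid chloride (thioesterification) should proceed cleanly; no stereocentre is involved.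

Step 2
Reactants: 3 S-ethyl 2-methylpropanethioate
Product: 5 {[1-(ethylsulfanyl)-2-methylprop-1-en-1-yl]oxy}trimethylsilane, via lithium enolate 4 (not isolated)
Conditions: LiN(iPr)2, THF, −78 °C; then Me3SiCl, −78 °C to rt
Reagents that add atoms: chlorotrimethylsilane, C[Si](C)(C)Cl
Why: Kinetic deprotonation and O-silylation of the thioester enolate (silyl ketene acetal formation) should give 5, whose olefin geometry is irrelevant because both β-substituents are methyl.

Step 3
Reactants: 6 2-(2-bromoethyl)-2-methyl-1,3-dioxolane; 7 diethyl oxalate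
Product: 9 ethyl 4-(2-methyl-1,3-dioxolan-2-yl)-2-oxobutanoate, via Grignard reagent 8 (not isolated)
Conditions: Mg, THF, rt; then added to 7 (2 equiv), THF, −78 °C; aq. NH4Cl
Reagents that add atoms: none
Why: Grignard acylation by inverse addition to excess oxalate at low temperature should stop at the α-keto ester because the tetrahedral intermediate survives until work-up.

Step 4
Reactants: 9 α-keto ester; 5 silyl ketene acetal
Product: 11 ethyl (2S)-2-[1-(ethylsulfanyl)-2-methyl-1-oxopropan-2-yl]-2-hydroxy-5-oxohexanoate, via silyl ether 10 (not isolated)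
Conditions: [Cu((S,S)-tBu-box)](OTf)2 (10 mol %), THF, −78 to −40 °C; then 1 M HCl, THF, rt
Reagents that add atoms: water, O
Why: Catalytic enantioselective Mukaiyama aldol addition, in which the keto ester chelates the square-planar copper bis(oxazoline) complex through both carbonyl groups and the ketene acetal attacks the open si face, should set C1 of ring A (S) and join it to C6, and the acid work-up removes the silyl ether and the dioxolane.

Step 5
Reactants: 11 hydroxy thioester
Product: 12 ethyl (2S)-2-hydroxy-2-(2-methyl-1-oxopropan-2-yl)-5-oxohexanoate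
Conditions: Et3SiH, Pd/C (10 %), acetone, rt
Reagents that add atoms: none
Why: Fukuyama reduction (insertion of palladium into the C–S bond, then hydride transfer from the silane) should convert only the thioester into the aldehyde and leave ester, ketone and alcohol untouched.

Step 6
Reactants: 12 keto aldehyde
Product: 14 ethyl (2S)-2-hydroxy-5-methyl-2-(2-methylbut-3-en-2-yl)hex-5-enoate, via keto alkene 13 (not isolated)
Conditions: Ph3PCH3Br, KN(SiMe3)2, THF, 0 °C; 12 added at −78 °C, then rt
Reagents that add atoms: methyltriphenylphosphonium bromide, C[P+](c1ccccc1)(c1ccccc1)c1ccccc1.[Br-]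
Why: Twofold Wittig methylenation should take the aldehyde at −78 °C (faster than retro-aldol of the β-alkoxide) and the methyl ketone on warming, while the hindered ester stays inert.

Step 7
Reactants: 14 diene ester
Product: 15 (2S)-2-hydroxy-N-methoxy-N,5-dimethyl-2-(2-methylbut-3-en-2-yl)hex-5-enamide
Conditions: MeNH(OMe)·HCl, AlMe3, CH2Cl2, 0 °C to reflux; aq. potassium sodium tartrate
Reagents that add atoms: N,O-dimethylhydroxylamine hydrochloride, CNOC.Cl
Why: Aluminium amide aminolysis of the ester (Weinreb amide formation) should be assisted by the α-alkoxide, which holds aluminium next to the ester carbonyl.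

Step 8
Reactants: 15 Weinreb amide
Product: 16 (5S)-5-hydroxy-8-methyl-5-(2-methylbut-3-en-2-yl)nona-1,8-dien-4-one
Conditions: allylMgBr, THF, −78 to −20 °C; aq. NH4Cl at −78 °C
Reagents that add atoms: allylmagnesium bromide, C=CC[Mg]Br
Why: Grignard addition to the Weinreb amide should stop at the ketone through the chelated tetrahedral intermediate, and the cold buffered quench avoids conjugation of the β,γ-unsaturated ketone.

Step 9
Reactants: 17 methyl (2R)-3-hydroxy-2-methylpropanoate
Product: 18 methyl (2R)-3-[(tert-butyldiphenylsilyl)oxy]-2-methylpropanoate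
Conditions: tBuPh2SiCl, imidazole, DMF, rt
Reagents that add atoms: tert-butyl(chloro)diphenylsilane, CC(C)(C)[Si](Cl)(c1ccccc1)c1ccccc1
Why: Silylation of the primary alcohol does not touch the purchased stereocentre, which becomes the propanoate α-carbon.

Step 10
Reactants: 18 silyl ether ester
Product: 19 (2R)-3-[(tert-butyldiphenylsilyl)oxy]-2-methylpropanal
Conditions: iBu2AlH, CH2Cl2, −78 °C; aq. potassium sodium tartrate
Reagents that add atoms: none
Why: Partial ester reduction through the aluminium hemiacetal, stable at −78 °C, should give the aldehyde, which is used at once to avoid epimerisation.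

Step 11
Reactants: 19 aldehyde
Product: 20 (2R,3R)-1-[(tert-butyldiphenylsilyl)oxy]-2-methylhex-5-en-3-ol
Conditions: (+)-Ipc2B(allyl), Et2O, −78 °C; then NaOH, H2O2, 0 °C
Reagents that add atoms: (+)-B-allyldiisopinocampheylborane, C=CCB(C1CC2CC(C1C)C2(C)C)C1CC2CC(C1C)C2(C)C
Why: Brown allylation through a chair six-membered transition state should set the carbinol centre (3R) under reagent control, in the matched Felkin–Anh sense for the (R)-aldehyde (2,3-syn).

Step 12
Reactants: 16 triene ketone; 20 homoallylic alcohol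
Product: 22 (2S)-2-[(3E,6R,7R)-8-[(tert-butyldiphenylsilyl)oxy]-6-hydroxy-3,7-dimethyloct-3-en-1-yl]-2-hydroxy-3,3-dimethylcyclohex-4-en-1-one, via cyclohexenone 21 (not isolated)
Conditions: (H2IMes)(PCy3)Cl2Ru=CHPh (second-generation Grubbs catalyst, 5 mol %), 1,4-benzoquinone (10 mol %), CH2Cl2 (5 mM), 40 °C; then 20 (3 equiv), catalyst (5 mol %), concentration to 0.2 M, 40 °C
Reagents that add atoms: none
Why: The ruthenium alkylidene loads onto the unhindered allyl terminus of 16 and closes ring A by [2+2] cycloaddition and cycloreversion with the vinyl group on C6, which forms C4=C5 and releases ethylene; the alkylidene derived from added 20 then undergoes cross metathesis with the remaining isopropenyl group. The closest known reaction types are ring-closing metathesis of 1,7-dienes to cyclohexenes run in one flask with a cross metathesis, and cross metathesis of 2-methyl-1-alkenes with terminal olefins to trisubstituted olefins. Ring A is closed as a six-membered ring through the two internal olefin carbons of two monosubstituted termini. No stereocentre is formed: the ring olefin is necessarily cis, and the side-chain olefin (drawn E) may be an E/Z mixture because step 16 turns both into the same tertiary radical. The step needs chemoselectivity (ring closure before cross metathesis, no ring closure onto the isopropenyl group); this is secured by the vicinal fully substituted carbons C1 and C6 (Thorpe–Ingold compression of the two reacting arms), by the reluctance of the 1,1-disubstituted olefin to cyclise (seven-membered or trisubstituted six-membered ring) and by dilution in the first phase, while benzoquinone suppresses hydride-induced migration of the β,γ-unsaturated ketone.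

Step 13
Reactants: 22 cyclohexenone
Product: 23 (2S)-2-[(3E,6R,7R)-8-[(tert-butyldiphenylsilyl)oxy]-6-hydroxy-3,7-dimethyloct-3-en-1-yl]-2-hydroxy-3,3-dimethylcyclohexan-1-one
Conditions: H2 (3 atm), RhCl(PPh3)3 (10 mol %), benzene, rt
Reagents that add atoms: none
Why: Homogeneous hydrogenation with Wilkinson's catalyst discriminates by olefin substitution, so the cis-disubstituted ring olefin (or its conjugated isomer) should be saturated while the trisubstituted side-chain olefin survives.

Step 14
Reactants: 23 hydroxy ketone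
Product: 24 (1S)-1-[(3E,6R,7R)-8-[(tert-butyldiphenylsilyl)oxy]-6-hydroxy-3,7-dimethyloct-3-en-1-yl]-6,6-dimethyl-2-[(trimethylsilyl)methyl]cyclohexane-1,2-diol (both C2 epimers)
Conditions: Me3SiCH2Li, CeCl3, THF, −78 to 0 °C; aq. NH4Cl
Reagents that add atoms: (trimethylsilyl)methyllithium, C[Si](C)(C)C[Li]
Why: 1,2-Addition of the organocerium reagent to the hindered, enolisable ketone (first half of a Peterson olefination) should give the β-hydroxysilane as a masked methylidene; the new C2 centre is not controlled and is destroyed in step 20.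

Step 15
Reactants: 24 triol
Product: 25 (2R,3R,5E)-1-[(tert-butyldiphenylsilyl)oxy]-8-[(1S)-1,2-dihydroxy-6,6-dimethyl-2-[(trimethylsilyl)methyl]cyclohexyl]-2,6-dimethyloct-5-en-3-yl methanesulfonate
Conditions: MsCl, pyridine, CH2Cl2, 0 °C
Reagents that add atoms: methanesulfonyl chloride, CS(=O)(=O)Cl
Why: Sulfonylation under pyridine conditions should take only the secondary hydroxyl (both tertiary hydroxyls are inert) with retention at the carbinol carbon.

Step 16
Reactants: 25 mesylate
Product: 26 (2R,3R,6R)-1-[(tert-butyldiphenylsilyl)oxy]-8-[(1S)-1,2-dihydroxy-6,6-dimethyl-2-[(trimethylsilyl)methyl]cyclohexyl]-2,6-dimethyl-6-[(triethylsilyl)peroxy]octan-3-yl methanesulfonate (formed together with its 6S epimer)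
Conditions: Co(thd)2 (10 mol %; thd = 2,2,6,6-tetramethylheptane-3,5-dionate), O2 (1 atm), Et3SiH, ClCH2CH2Cl, rt
Reagents that add atoms: dioxygen, O=O; triethylsilane, CC[SiH](CC)CC
Why: Mukaiyama–Isayama hydroperoxysilylation (hydrogen-atom transfer from a cobalt hydride to the less substituted olefin carbon, trapping of the tertiary radical by dioxygen, silylation) should place the peroxide on the future C6 of ring B, but the planar radical is attacked from both faces and this centre is not controlled.

Step 17
Reactants: 26 silyl peroxide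
Product: 29 (2R)-2-[(3S,6R)-6-{2-[(1S)-1,2-dihydroxy-6,6-dimethyl-2-[(trimethylsilyl)methyl]cyclohexyl]ethyl}-6-methyl-1,2-dioxan-3-yl]propan-1-ol, via peroxide anion 27 (not isolated), via dioxane silyl ether 28 (not isolated)
Conditions: Bu4NF (1.1 equiv), THF, −20 to 0 °C; then Bu4NF (2 equiv), rt; chromatographic removal of the C6 epimer of ring B
Reagents that add atoms: none
Why: Fluoride cleaves the O–Si bond of the silyl peroxide and the peroxide anion displaces the mesylate in a 6-exo-tet SN2 reaction (intramolecular peroxide alkylation) that closes ring B with inversion and so sets C3 (S), after which more fluoride removes the silyl ether; the C6 epimer cyclises likewise and is separated here.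

Step 18
Reactants: 29 dioxane alcohol
Product: 30 (2S)-2-[(3S,6R)-6-{2-[(1S)-1,2-dihydroxy-6,6-dimethyl-2-[(trimethylsilyl)methyl]cyclohexyl]ethyl}-6-methyl-1,2-dioxan-3-yl]propanoic acid
Conditions: TEMPO (10 mol %), NaClO2, NaOCl (2 mol %), MeCN, phosphate buffer (pH 6.7), 35 °C
Reagents that add atoms: sodium chlorite, [Na+].[O-]Cl=O
Why: Oxoammonium/chlorite oxidation of the primary alcohol to the acid at near-neutral pH should spare the peroxide, the tertiary diol (no glycol cleavage) and the α-stereocentre, and no olefin is present at this stage.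

Step 19
Reactants: 30 acid
Product: 31 methyl (2S)-2-[(3S,6R)-6-{2-[(1S)-1,2-dihydroxy-6,6-dimethyl-2-[(trimethylsilyl)methyl]cyclohexyl]ethyl}-6-methyl-1,2-dioxan-3-yl]propanoate
Conditions: Me3SiCHN2, toluene/MeOH, 0 °C
Reagents that add atoms: (trimethylsilyl)diazomethane, C[Si](C)(C)C=[N+]=[N-]
Why: Esterification by O-alkylation of the carboxylate with the diazonium ion formed on protonation is base-free, so β-elimination of the peroxide from the ester is avoided.

Step 20
Reactants: 31 β-hydroxysilane ester
Product: 32 methyl (2S)-2-[(3S,6R)-6-{2-[(1S)-1-hydroxy-2,2-dimethyl-6-methylidenecyclohexyl]ethyl}-6-methyl-1,2-dioxan-3-yl]propanoate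
Conditions: 48 % aq. HF, MeCN, 0 °C
Reagents that add atoms: none
Why: Acid-induced Peterson elimination (ionisation of the hydroxyl β to silicon, loss of the silyl group) should give the exocyclic methylidene regiospecifically, while the C1 hydroxyl, which has no β-silicon, stays.

**Compound list**

1 | 2-methylpropanoyl chloride | CC(C)C(=O)Cl | starting material
2 | ethanethiol | CCS | starting material
3 | S-ethyl 2-methylpropanethioate | CCSC(=O)C(C)C | intermediate
4 | lithium 1-(ethylsulfanyl)-2-methylprop-1-en-1-olate | CC(C)=C([O-])SCC.[Li+] | intermediate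
5 | {[1-(ethylsulfanyl)-2-methylprop-1-en-1-yl]oxy}trimethylsilane | CC(C)=C(SCC)O[Si](C)(C)C | intermediate
6 | 2-(2-bromoethyl)-2-methyl-1,3-dioxolane | CC1(CCBr)OCCO1 | starting material
7 | diethyl oxalate | CCOC(=O)C(=O)OCC | starting material
8 | [2-(2-methyl-1,3-dioxolan-2-yl)ethyl]magnesium bromide | CC1(CC[Mg]Br)OCCO1 | intermediate
9 | ethyl 4-(2-methyl-1,3-dioxolan-2-yl)-2-oxobutanoate | CCOC(=O)C(=O)CCC1(C)OCCO1 | intermediate
10 | ethyl (2S)-2-[1-(ethylsulfanyl)-2-methyl-1-oxopropan-2-yl]-4-(2-methyl-1,3-dioxolan-2-yl)-2-[(trimethylsilyl)oxy]butanoate | CCOC(=O)[C@](O[Si](C)(C)C)(CCC1(C)OCCO1)C(C)(C)C(=O)SCC | intermediate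
11 | ethyl (2S)-2-[1-(ethylsulfanyl)-2-methyl-1-oxopropan-2-yl]-2-hydroxy-5-oxohexanoate | CCOC(=O)[C@](O)(CCC(C)=O)C(C)(C)C(=O)SCC | intermediate
12 | ethyl (2S)-2-hydroxy-2-(2-methyl-1-oxopropan-2-yl)-5-oxohexanoate | CCOC(=O)[C@](O)(CCC(C)=O)C(C)(C)C=O | intermediate
13 | ethyl (2S)-2-hydroxy-2-(2-methylbut-3-en-2-yl)-5-oxohexanoate | CCOC(=O)[C@](O)(CCC(C)=O)C(C)(C)C=C | intermediate
14 | ethyl (2S)-2-hydroxy-5-methyl-2-(2-methylbut-3-en-2-yl)hex-5-enoate | CCOC(=O)[C@](O)(CCC(C)=C)C(C)(C)C=C | intermediate
15 | (2S)-2-hydroxy-N-methoxy-N,5-dimethyl-2-(2-methylbut-3-en-2-yl)hex-5-enamide | CON(C)C(=O)[C@](O)(CCC(C)=C)C(C)(C)C=C | intermediate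
16 | (5S)-5-hydroxy-8-methyl-5-(2-methylbut-3-en-2-yl)nona-1,8-dien-4-one | C=CCC(=O)[C@](O)(CCC(C)=C)C(C)(C)C=C | intermediate
17 | methyl (2R)-3-hydroxy-2-methylpropanoate | COC(=O)[C@H](C)CO | starting material
18 | methyl (2R)-3-[(tert-butyldiphenylsilyl)oxy]-2-methylpropanoate | COC(=O)[C@H](C)CO[Si](c1ccccc1)(c1ccccc1)C(C)(C)C | intermediate
19 | (2R)-3-[(tert-butyldiphenylsilyl)oxy]-2-methylpropanal | O=C[C@H](C)CO[Si](c1ccccc1)(c1ccccc1)C(C)(C)C | intermediate
20 | (2R,3R)-1-[(tert-butyldiphenylsilyl)oxy]-2-methylhex-5-en-3-ol | C=CC[C@@H](O)[C@H](C)CO[Si](c1ccccc1)(c1ccccc1)C(C)(C)C | intermediate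
21 | (2S)-2-hydroxy-3,3-dimethyl-2-(3-methylbut-3-en-1-yl)cyclohex-4-en-1-one | O=C1CC=CC(C)(C)[C@@]1(O)CCC(C)=C | intermediate
22 | (2S)-2-[(3E,6R,7R)-8-[(tert-butyldiphenylsilyl)oxy]-6-hydroxy-3,7-dimethyloct-3-en-1-yl]-2-hydroxy-3,3-dimethylcyclohex-4-en-1-one | O=C1CC=CC(C)(C)[C@@]1(O)CC/C(C)=C/C[C@@H](O)[C@H](C)CO[Si](c1ccccc1)(c1ccccc1)C(C)(C)C | intermediate
23 | (2S)-2-[(3E,6R,7R)-8-[(tert-butyldiphenylsilyl)oxy]-6-hydroxy-3,7-dimethyloct-3-en-1-yl]-2-hydroxy-3,3-dimethylcyclohexan-1-one | O=C1CCCC(C)(C)[C@@]1(O)CC/C(C)=C/C[C@@H](O)[C@H](C)CO[Si](c1ccccc1)(c1ccccc1)C(C)(C)C | intermediate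
24 | (1S)-1-[(3E,6R,7R)-8-[(tert-butyldiphenylsilyl)oxy]-6-hydroxy-3,7-dimethyloct-3-en-1-yl]-6,6-dimethyl-2-[(trimethylsilyl)methyl]cyclohexane-1,2-diol (both C2 epimers) | C[Si](C)(C)CC1(O)CCCC(C)(C)[C@@]1(O)CC/C(C)=C/C[C@@H](O)[C@H](C)CO[Si](c1ccccc1)(c1ccccc1)C(C)(C)C | intermediate
25 | (2R,3R,5E)-1-[(tert-butyldiphenylsilyl)oxy]-8-[(1S)-1,2-dihydroxy-6,6-dimethyl-2-[(trimethylsilyl)methyl]cyclohexyl]-2,6-dimethyloct-5-en-3-yl methanesulfonate | C[Si](C)(C)CC1(O)CCCC(C)(C)[C@@]1(O)CC/C(C)=C/C[C@@H](OS(C)(=O)=O)[C@H](C)CO[Si](c1ccccc1)(c1ccccc1)C(C)(C)C | intermediate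
26 | (2R,3R,6R)-1-[(tert-butyldiphenylsilyl)oxy]-8-[(1S)-1,2-dihydroxy-6,6-dimethyl-2-[(trimethylsilyl)methyl]cyclohexyl]-2,6-dimethyl-6-[(triethylsilyl)peroxy]octan-3-yl methanesulfonate (with its 6S epimer) | C[Si](C)(C)CC1(O)CCCC(C)(C)[C@@]1(O)CC[C@](C)(OO[Si](CC)(CC)CC)CC[C@@H](OS(C)(=O)=O)[C@H](C)CO[Si](c1ccccc1)(c1ccccc1)C(C)(C)C | intermediate
27 | tetrabutylammonium salt of the (6R)-hydroperoxide anion derived from 26 | C[Si](C)(C)CC1(O)CCCC(C)(C)[C@@]1(O)CC[C@](C)(O[O-])CC[C@@H](OS(C)(=O)=O)[C@H](C)CO[Si](c1ccccc1)(c1ccccc1)C(C)(C)C.CCCC[N+](CCCC)(CCCC)CCCC | intermediate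
28 | (2R)-2-[(3S,6R)-6-{2-[(1S)-1,2-dihydroxy-6,6-dimethyl-2-[(trimethylsilyl)methyl]cyclohexyl]ethyl}-6-methyl-1,2-dioxan-3-yl]propyl tert-butyldiphenylsilyl ether | C[Si](C)(C)CC1(O)CCCC(C)(C)[C@@]1(O)CC[C@@]1(C)CC[C@@H]([C@H](C)CO[Si](c2ccccc2)(c2ccccc2)C(C)(C)C)OO1 | intermediate
29 | (2R)-2-[(3S,6R)-6-{2-[(1S)-1,2-dihydroxy-6,6-dimethyl-2-[(trimethylsilyl)methyl]cyclohexyl]ethyl}-6-methyl-1,2-dioxan-3-yl]propan-1-ol | C[Si](C)(C)CC1(O)CCCC(C)(C)[C@@]1(O)CC[C@@]1(C)CC[C@@H]([C@H](C)CO)OO1 | intermediate
30 | (2S)-2-[(3S,6R)-6-{2-[(1S)-1,2-dihydroxy-6,6-dimethyl-2-[(trimethylsilyl)methyl]cyclohexyl]ethyl}-6-methyl-1,2-dioxan-3-yl]propanoic acid | C[Si](C)(C)CC1(O)CCCC(C)(C)[C@@]1(O)CC[C@@]1(C)CC[C@@H]([C@H](C)C(=O)O)OO1 | intermediate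
31 | methyl (2S)-2-[(3S,6R)-6-{2-[(1S)-1,2-dihydroxy-6,6-dimethyl-2-[(trimethylsilyl)methyl]cyclohexyl]ethyl}-6-methyl-1,2-dioxan-3-yl]propanoate | C[Si](C)(C)CC1(O)CCCC(C)(C)[C@@]1(O)CC[C@@]1(C)CC[C@@H]([C@H](C)C(=O)OC)OO1 | intermediate
32 | methyl (2S)-2-[(3S,6R)-6-{2-[(1S)-1-hydroxy-2,2-dimethyl-6-methylidenecyclohexyl]ethyl}-6-methyl-1,2-dioxan-3-yl]propanoate | C=C1CCCC(C)(C)[C@@]1(O)CC[C@@]1(C)CC[C@@H]([C@H](C)C(=O)OC)OO1 | target

**Step count and risks**

Total step count: 20. Longest linear sequence: 16 steps (1 → 3 → 5 → 11 → 12 → 14 → 15 → 16 → 22 → 23 → 24 → 25 → 26 → 29 → 30 → 31 → 32).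

Steps most likely to fail:

1. Step 16: dioxygen traps a planar tertiary radical without facial discrimination, so C6 of ring B is not controlled and material is lost at the separation in step 17. The fallback sets out from 25 and comes back at 29. E2 elimination of the mesylate of geometrically pure (5E)-25 with DBU in toluene at 80 °C should give the conjugated (3E,5E)-diene silyl ether F1. Bu4NF then removes the silyl ether to give the dienol F2. Sensitised photo-oxygenation (O2, tetraphenylporphyrin, light, CCl4, 0 °C) adds singlet oxygen suprafacially across the diene to give the 3,6-dihydro-1,2-dioxine F3. The olefin geometry thereby fixes C6 relative to C3 of ring B (the two outer substituents end up cis). The face has to be steered by hydrogen bonding of the homoallylic hydroxyl, because a purely steric allylic-strain model predicts the opposite face. Diimide (2-nitrobenzenesulfonohydrazide, Et3N) saturates the ring olefin and gives 29. The ene reaction is the competing pathway.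

2. Step 4: slow addition of the fully substituted ketene acetal 5 to the chelated keto ester, which would let the uncatalysed background reaction erode the enantiomeric purity. The fallback sets out from 9 and comes back at 10. S-Ethyl propanethioate is converted as in step 2 into its trimethylsilyl ketene acetal F4, the nucleophile class for which this catalyst is established. Its addition to 9 under the conditions of step 4, with a non-acidic work-up, should give the silyl ether F5 with the same sense at C1. Deprotonation of F5 with LiN(iPr)2 and methylation with MeI completes the gem-dimethyl carbon and gives 10, which is hydrolysed to 11 as in step 4.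

3. Step 7: no aminolysis at an ester carbonyl that is flanked by two fully substituted carbons, or retro-aldol cleavage under forcing conditions. The fallback sets out from 14 and comes back at 16. iBu2AlH at −78 °C reduces the ester to the α-hydroxy aldehyde F6. AllylMgBr adds to give the homoallylic diol F7 as a mixture of C4 epimers. Oxidation of the secondary alcohol with Dess–Martin periodinane gives 16.

**Further compounds**

F1 | step 16 | (1S)-1-[(3E,5E,7S)-8-[(tert-butyldiphenylsilyl)oxy]-3,7-dimethylocta-3,5-dien-1-yl]-6,6-dimethyl-2-[(trimethylsilyl)methyl]cyclohexane-1,2-diol | C[Si](C)(C)CC1(O)CCCC(C)(C)[C@@]1(O)CC/C(C)=C/C=C/[C@H](C)CO[Si](c1ccccc1)(c1ccccc1)C(C)(C)C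
F2 | step 16 | (2S,3E,5E)-8-[(1S)-1,2-dihydroxy-6,6-dimethyl-2-[(trimethylsilyl)methyl]cyclohexyl]-2,6-dimethylocta-3,5-dien-1-ol | C[Si](C)(C)CC1(O)CCCC(C)(C)[C@@]1(O)CC/C(C)=C/C=C/[C@H](C)CO
F3 | step 16 | (2R)-2-[(3S,6S)-6-{2-[(1S)-1,2-dihydroxy-6,6-dimethyl-2-[(trimethylsilyl)methyl]cyclohexyl]ethyl}-6-methyl-3,6-dihydro-1,2-dioxin-3-yl]propan-1-ol | C[Si](C)(C)CC1(O)CCCC(C)(C)[C@@]1(O)CC[C@@]1(C)C=C[C@@H]([C@H](C)CO)OO1
F4 | step 4 | {[1-(ethylsulfanyl)prop-1-en-1-yl]oxy}trimethylsilane | CC=C(SCC)O[Si](C)(C)C
F5 | step 4 | ethyl (2S)-2-[1-(ethylsulfanyl)-1-oxopropan-2-yl]-4-(2-methyl-1,3-dioxolan-2-yl)-2-[(trimethylsilyl)oxy]butanoate | CCOC(=O)[C@](O[Si](C)(C)C)(CCC1(C)OCCO1)C(C)C(=O)SCC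
F6 | step 7 | (2S)-2-hydroxy-5-methyl-2-(2-methylbut-3-en-2-yl)hex-5-enal | O=C[C@](O)(CCC(C)=C)C(C)(C)C=C
F7 | step 7 | (5S)-8-methyl-5-(2-methylbut-3-en-2-yl)nona-1,8-diene-4,5-diol | C=CCC(O)[C@](O)(CCC(C)=C)C(C)(C)C=C
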